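**Plan**

- Retrosynthesis: after removing the benzylic silyl ether, the benzoate ring is cut at C1–C2 and C5–C6. This ring carries CO2Me on C1 between OH on C2 and the aryloxy oxygen on C6, with CH3 on C4, which is the pattern a 1-methoxy-1-silyloxy-3-methylbutadiene and an ester-bearing aryl alkynyl ether give by [4+2] addition and aromatisation.
- The ynoate is cut at C(sp)–CO2Me and at aryl-O–C(sp), leading to a ring-B phenol and trichloroethylene. Ring B goes back to 4-methoxyphenol (prenyl O–C, one Dakin C–O, two Duff C–C bonds).
- Forward: ring B is decorated on a bought arene (steps 1–5), its hindered phenol oxygen is made into an alkynyl ether (steps 6–7), and the diene is prepared separately (step 8). The benzoate ring is then built de novo on that oxygen (step 9) and the silyl ether removed (step 10).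
- Stereochemistry: nothing has to be set. The only stereocentre on the way (the ketal carbon of the cycloadduct) and the geometries of the diene and the dichlorovinyl ether are erased.

Key step: step 9

Remark: the target has no stereocentre, no stereogenic double bond (the prenyl alkene carries two methyl groups) and no configurationally stable axis, so the compound as drawn is one achiral species and no asymmetric step is needed.

**Route**

Step 1
Reactants: 1 4-methoxyphenol
Product: 3 2-hydroxy-5-methoxybenzene-1,3-dicarbaldehyde, via Duff bis(aldimine) 2 (not isolated)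
Conditions: hexamethylenetetramine (4 equiv), TFA, reflux; then 4 M aq. HCl, rt
Reagents that add atoms: hexamethylenetetramine, C1N2CN3CN1CN(C2)C3; water, O
Why: Duff reaction in trifluoroacetic acid, in which iminium ions from the aminal attack both positions ortho to the phenol (para is blocked by OMe), the benzylic amines are oxidised to the aldimine stage by hydride transfer, and aqueous acid hydrolyses them to the dialdehyde.

Step 2
Reactants: 3 2-hydroxy-5-methoxybenzene-1,3-dicarbaldehyde
Product: 5 2,3-dihydroxy-5-methoxybenzaldehyde, via aryl formate 4 (not isolated)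
Conditions: 30% H2O2 (1.0 equiv, slow addition), aq. NaOH, THF/H2O, 0 °C to rt, under argon; then dilute HCl
Reagents that add atoms: hydrogen peroxide, OO
Why: Dakin oxidation (hydroperoxide addition, aryl migration to oxygen, saponification of the formate), expected to stop after one formyl group because the phenoxide charge of 3 is shared by two carbonyls, leaving each more electrophilic than the single carbonyl of the catecholate product.

Step 3
Reactants: 5 2,3-dihydroxy-5-methoxybenzaldehyde; 6 1-bromo-3-methylbut-2-ene
Product: 8 2-hydroxy-5-methoxy-3-[(3-methylbut-2-en-1-yl)oxy]benzaldehyde, via disodium catecholate 7 (not isolated)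
Conditions: NaH (2.1 equiv), DMSO, rt; then 6 (1.0 equiv), rt; dilute HCl work-up
Reagents that add atoms: none
Why: Williamson etherification of the catechol dianion, in which the 2-oxide is delocalised into the ortho formyl group so that the 3-oxide is the more nucleophilic site and takes the single equivalent of allylic bromide by SN2.

Step 4
Reactants: 8 2-hydroxy-5-methoxy-3-[(3-methylbut-2-en-1-yl)oxy]benzaldehyde
Product: 9 2-(hydroxymethyl)-4-methoxy-6-[(3-methylbut-2-en-1-yl)oxy]phenol
Conditions: NaBH4, MeOH, 0 °C; aq. NH4Cl work-up
Reagents that add atoms: none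
Why: Borohydride reduction of the aryl aldehyde, which leaves the phenol, the aryl ethers and the trisubstituted alkene untouched.

Step 5
Reactants: 9 2-(hydroxymethyl)-4-methoxy-6-[(3-methylbut-2-en-1-yl)oxy]phenol
Product: 10 2-{[(tert-butyldimethylsilyl)oxy]methyl}-4-methoxy-6-[(3-methylbut-2-en-1-yl)oxy]phenol
Conditions: TBSCl (1.05 equiv), imidazole, CH2Cl2, 0 °C
Reagents that add atoms: tert-butyldimethylsilyl chloride, CC(C)(C)[Si](C)(C)Cl
Why: Chemoselective silyl ether formation, since the primary benzylic alcohol is silylated faster than the hydrogen-bonded phenol flanked by two ortho substituents.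

Step 6
Reactants: 10 2-{[(tert-butyldimethylsilyl)oxy]methyl}-4-methoxy-6-[(3-methylbut-2-en-1-yl)oxy]phenol; 11 trichloroethylene
Product: 12 tert-butyl[(2-{[(E)-1,2-dichloroethenyl]oxy}-5-methoxy-3-[(3-methylbut-2-en-1-yl)oxy]phenyl)methoxy]dimethylsilane
Conditions: 11 (2 equiv), K2CO3 (3 equiv), DMF, 70 °C
Reagents that add atoms: none
Why: Base dehydrochlorinates trichloroethylene to dichloroacetylene and the phenoxide adds to this small linear electrophile in anti fashion (nucleophilic addition to a haloalkyne), a known way to aryl (E)-1,2-dichlorovinyl ethers that tolerates ortho substitution because no arylation of the hindered oxygen is involved.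

Step 7
Reactants: 12 the (E)-1,2-dichlorovinyl ether
Product: 15 methyl 3-(2-{[(tert-butyldimethylsilyl)oxy]methyl}-4-methoxy-6-[(3-methylbut-2-en-1-yl)oxy]phenoxy)prop-2-ynoate, via chloroethynyl ether 13 (not isolated), via lithium aryloxyacetylide 14 (not isolated)
Conditions: n-BuLi (2.3 equiv), THF, –78 to –40 °C; then transfer into ClCO2Me (3 equiv), THF, –78 to 0 °C; pH 7 buffer, Et3N-deactivated silica
Reagents that add atoms: methyl chloroformate, COC(=O)Cl
Why: Dehydrochlorination of the dichlorovinyl ether to the chloroalkyne, chlorine–lithium exchange to the lithium alkynyl ether and C-acylation of this acetylide with a chloroformate (inverse addition to avoid attack on the product) is the established route from dichlorovinyl ethers to substituted ynol ethers.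

Step 8
Reactants: 16 methyl 3-methylbut-2-enoate
Product: 18 (1Z)-1-methoxy-3-methyl-1-[(trimethylsilyl)oxy]buta-1,3-diene, via lithium dienolate 17 (not isolated)
Conditions: LDA (1.1 equiv), THF, –78 °C; TMSCl (1.2 equiv), –78 °C to rt; pentane, filtration, distillation
Reagents that add atoms: chlorotrimethylsilane, C[Si](C)(C)Cl
Why: Kinetic γ-deprotonation of the senecioate gives the extended lithium dienolate, and O-silylation by the hard silyl chloride gives the vinylketene silyl acetal (silyl ketene acetal formation).

Step 9
Reactants: 15 the aryloxypropiolate; 18 (1Z)-1-methoxy-3-methyl-1-[(trimethylsilyl)oxy]buta-1,3-diene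
Product: 21 methyl 2-(2-{[(tert-butyldimethylsilyl)oxy]methyl}-4-methoxy-6-[(3-methylbut-2-en-1-yl)oxy]phenoxy)-6-hydroxy-4-methylbenzoate, via cyclohexadiene cycloadduct 19 (not isolated), via aryl trimethylsilyl ether 20 (not isolated)
Conditions: 18 (3 equiv), toluene, 100 °C, sealed tube; then 10% aq. citric acid, THF, rt
Reagents that add atoms: none
Why: Proposed new method: the vinylketene silyl acetal 18 should add across the push–pull alkyne 15 in a thermal, strongly asynchronous [4+2] cycloaddition, its unsubstituted CH2 terminus (largest HOMO coefficient) bonding to the aryloxy-bearing β-carbon of the ynoate (largest LUMO coefficient, the Michael position) and its acetal carbon to the ester-bearing α-carbon; the closest known reaction type is the Diels–Alder–aromatisation of 1-alkoxy-1-silyloxybutadienes with propiolates and acetylenedicarboxylates to salicylates, which has not been shown with a 3-aryloxypropiolate. The benzoate ring is closed as a six-membered carbocycle in this intermolecular [4+2] mode, forming C1–C2 and C5–C6 of the future arene and giving the 1,4-cyclohexadiene 19. Because 19 holds a mixed methyl silyl ketal opposite a doubly activated CH2, 1,4-elimination of methanol gives the aryl silyl ether 20, and mild aqueous acid then removes the trimethylsilyl group to give the hydrogen-bonded salicylate 21 while the primary TBS ether survives. No stereocentre remains, since the ketal carbon of 19 is formed racemic and is flattened on aromatisation, and the C1 geometry of 18 is erased in the same way. The only selectivity needed is regiochemical (aryloxy and hydroxyl both ortho to the ester, methyl para), and it is secured by the matched polarisation of the partners: the ester directs the nucleophilic diene terminus to the β-carbon, and the aryloxy donor on that same carbon does not reverse this. The lower dienophilicity of a donor-substituted ynoate is met by an excess of the very electron-rich diene and heating in a non-polar solvent, kept below the temperature at which the prenyl aryl ether would undergo Claisen rearrangement.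

Step 10
Reactants: 21 the TBS-protected diaryl ether
Product: 22 methyl 2-hydroxy-6-{2-(hydroxymethyl)-4-methoxy-6-[(3-methylbut-2-en-1-yl)oxy]phenoxy}-4-methylbenzoate
Conditions: TBAF (1.2 equiv), AcOH (1.2 equiv), THF, 0 °C to rt
Reagents that add atoms: none
Why: Fluoride-mediated cleavage of the primary silyl ether, buffered with acetic acid so that the freed benzylic oxygen is not left as an alkoxide that could lactonise onto the neighbouring salicylate ester.

**Compound list**

1 | 4-methoxyphenol | COc1ccc(O)cc1 | starting material
2 | 2,6-bis(iminomethyl)-4-methoxyphenol (Duff bis(aldimine), simplest form of the iminium stage) | COc1cc(C=N)c(O)c(C=N)c1 | intermediate (not isolated)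
3 | 2-hydroxy-5-methoxybenzene-1,3-dicarbaldehyde | COc1cc(C=O)c(O)c(C=O)c1 | intermediate
4 | 3-formyl-2-hydroxy-5-methoxyphenyl formate | COc1cc(C=O)c(O)c(OC=O)c1 | intermediate (not isolated)
5 | 2,3-dihydroxy-5-methoxybenzaldehyde | COc1cc(O)c(O)c(C=O)c1 | intermediate
6 | 1-bromo-3-methylbut-2-ene (prenyl bromide) | CC(C)=CCBr | starting material
7 | disodium 3-formyl-5-methoxybenzene-1,2-diolate | COc1cc([O-])c([O-])c(C=O)c1.[Na+].[Na+] | intermediate (not isolated)
8 | 2-hydroxy-5-methoxy-3-[(3-methylbut-2-en-1-yl)oxy]benzaldehyde | COc1cc(C=O)c(O)c(OCC=C(C)C)c1 | intermediate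
9 | 2-(hydroxymethyl)-4-methoxy-6-[(3-methylbut-2-en-1-yl)oxy]phenol | COc1cc(CO)c(O)c(OCC=C(C)C)c1 | intermediate
10 | 2-{[(tert-butyldimethylsilyl)oxy]methyl}-4-methoxy-6-[(3-methylbut-2-en-1-yl)oxy]phenol | COc1cc(CO[Si](C)(C)C(C)(C)C)c(O)c(OCC=C(C)C)c1 | intermediate
11 | trichloroethylene | ClC=C(Cl)Cl | starting material
12 | tert-butyl[(2-{[(E)-1,2-dichloroethenyl]oxy}-5-methoxy-3-[(3-methylbut-2-en-1-yl)oxy]phenyl)methoxy]dimethylsilane | COc1cc(CO[Si](C)(C)C(C)(C)C)c(O/C(Cl)=C\Cl)c(OCC=C(C)C)c1 | intermediate
13 | tert-butyl({2-[(chloroethynyl)oxy]-5-methoxy-3-[(3-methylbut-2-en-1-yl)oxy]phenyl}methoxy)dimethylsilane | COc1cc(CO[Si](C)(C)C(C)(C)C)c(OC#CCl)c(OCC=C(C)C)c1 | intermediate (not isolated)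
14 | lithium 2-(2-{[(tert-butyldimethylsilyl)oxy]methyl}-4-methoxy-6-[(3-methylbut-2-en-1-yl)oxy]phenoxy)ethynide | COc1cc(CO[Si](C)(C)C(C)(C)C)c(OC#C[Li])c(OCC=C(C)C)c1 | intermediate (not isolated)
15 | methyl 3-(2-{[(tert-butyldimethylsilyl)oxy]methyl}-4-methoxy-6-[(3-methylbut-2-en-1-yl)oxy]phenoxy)prop-2-ynoate | COC(=O)C#COc1c(CO[Si](C)(C)C(C)(C)C)cc(OC)cc1OCC=C(C)C | intermediate
16 | methyl 3-methylbut-2-enoate | COC(=O)C=C(C)C | starting material
17 | lithium 1-methoxy-3-methylbuta-1,3-dien-1-olate (1E; same spatial arrangement as 18) | CO/C(O[Li])=C/C(C)=C | intermediate (not isolated)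
18 | (1Z)-1-methoxy-3-methyl-1-[(trimethylsilyl)oxy]buta-1,3-diene | CO/C(O[Si](C)(C)C)=C/C(C)=C | intermediate
19 | methyl 2-(2-{[(tert-butyldimethylsilyl)oxy]methyl}-4-methoxy-6-[(3-methylbut-2-en-1-yl)oxy]phenoxy)-6-methoxy-4-methyl-6-[(trimethylsilyl)oxy]cyclohexa-1,4-diene-1-carboxylate (racemic at C6) | COC(=O)C1=C(Oc2c(CO[Si](C)(C)C(C)(C)C)cc(OC)cc2OCC=C(C)C)CC(C)=CC1(OC)O[Si](C)(C)C | intermediate (not isolated)
20 | methyl 2-(2-{[(tert-butyldimethylsilyl)oxy]methyl}-4-methoxy-6-[(3-methylbut-2-en-1-yl)oxy]phenoxy)-4-methyl-6-[(trimethylsilyl)oxy]benzoate | COC(=O)c1c(O[Si](C)(C)C)cc(C)cc1Oc1c(CO[Si](C)(C)C(C)(C)C)cc(OC)cc1OCC=C(C)C | intermediate (not isolated)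
21 | methyl 2-(2-{[(tert-butyldimethylsilyl)oxy]methyl}-4-methoxy-6-[(3-methylbut-2-en-1-yl)oxy]phenoxy)-6-hydroxy-4-methylbenzoate | COC(=O)c1c(O)cc(C)cc1Oc1c(CO[Si](C)(C)C(C)(C)C)cc(OC)cc1OCC=C(C)C | intermediate
22 | methyl 2-hydroxy-6-{2-(hydroxymethyl)-4-methoxy-6-[(3-methylbut-2-en-1-yl)oxy]phenoxy}-4-methylbenzoate | COC(=O)c1c(O)cc(C)cc1Oc1c(CO)cc(OC)cc1OCC=C(C)C | target

**Count**

Total steps: 10. Longest linear sequence: 9 (steps 1–7, 9, 10; step 8 is the one-step side branch to the diene).

**Steps most likely to fail, with fallbacks**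

Step 9 (new method). The donor-substituted ynoate may react too slowly, so that the diene is lost to hydrolysis or oligomerisation first. A stepwise vinylogous Michael addition may also be followed by expulsion of the aryloxide instead of ring closure, and prolonged heating may start Claisen migration of the prenyl group.

The fallback uses known chemistry, sets out from phenol 10 and comes back at 21. Ring A is taken as a ready-made arene and the diaryl ether is made by cross-coupling. Commercial 2,6-dihydroxy-4-methylbenzoic acid is condensed with acetone (TFAA, TFA) to 5-hydroxy-2,2,7-trimethyl-4H-1,3-benzodioxin-4-one F1. This is triflated (Tf2O, pyridine, CH2Cl2, 0 °C) to 2,2,7-trimethyl-4-oxo-4H-1,3-benzodioxin-5-yl trifluoromethanesulfonate F2. Palladium-catalysed C–O coupling of 10 with F2 (Pd(OAc)2, t-BuXPhos, K3PO4, toluene, 100 °C; Buchwald–Hartwig etherification) should give 5-(2-{[(tert-butyldimethylsilyl)oxy]methyl}-4-methoxy-6-[(3-methylbut-2-en-1-yl)oxy]phenoxy)-2,2,7-trimethyl-4H-1,3-benzodioxin-4-one F3. Methanolysis (K2CO3, MeOH, rt) opens the acetonide to the methyl salicylate 21, from which step 10 follows unchanged.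

Step 7. The lithiated dichlorovinyl ether may expel the aryloxide by β-elimination and return the phenoxide. Excess butyllithium or acetylide may add to the electrophilic push–pull alkyne, and the ynol ether may be hydrated during work-up.

The fallback avoids organolithium reagents, sets out from phenol 10 and comes back at 15. Methyl 3,3-dibromoprop-2-enoate F4 is made by Ramirez dibromo-olefination of methyl glyoxylate (CBr4, PPh3, CH2Cl2, 0 °C). Nucleophilic vinylic substitution by the phenoxide of 10 (Cs2CO3, MeCN, rt; addition–elimination at the β-carbon) should give methyl 3-bromo-3-(2-{[(tert-butyldimethylsilyl)oxy]methyl}-4-methoxy-6-[(3-methylbut-2-en-1-yl)oxy]phenoxy)prop-2-enoate F5 as a mixture of geometrical isomers. Dehydrobromination (LiHMDS, THF, –78 °C) should convert either isomer into ynoate 15 under non-aqueous conditions.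

Step 2. Oxidation may run on to the second formyl group, and the catecholate may be oxidised by air, so that material is lost to trihydroxyarene and quinone products.

The fallback introduces the two ortho substituents one at a time, sets out from 1 and comes back at 5. Magnesium-mediated ortho-formylation of 1 (MgCl2, Et3N, paraformaldehyde, MeCN, reflux; Casnati–Skattebøl) gives 2-hydroxy-5-methoxybenzaldehyde F6. Bromination ortho to the hydroxyl (Br2, NaOAc, AcOH, rt) gives 3-bromo-2-hydroxy-5-methoxybenzaldehyde F7. Copper-mediated hydroxy-debromination (aq. NaOH, Cu powder, reflux, then acid) then gives catechol aldehyde 5.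

**Further compounds**

F1 | step 9 | 5-hydroxy-2,2,7-trimethyl-4H-1,3-benzodioxin-4-one | CC1(C)OC(=O)c2c(O)cc(C)cc2O1
F2 | step 9 | 2,2,7-trimethyl-4-oxo-4H-1,3-benzodioxin-5-yl trifluoromethanesulfonate | CC1(C)OC(=O)c2c(OS(=O)(=O)C(F)(F)F)cc(C)cc2O1
F3 | step 9 | 5-(2-{[(tert-butyldimethylsilyl)oxy]methyl}-4-methoxy-6-[(3-methylbut-2-en-1-yl)oxy]phenoxy)-2,2,7-trimethyl-4H-1,3-benzodioxin-4-one | CC1(C)OC(=O)c2c(Oc3c(CO[Si](C)(C)C(C)(C)C)cc(OC)cc3OCC=C(C)C)cc(C)cc2O1
F4 | step 7 | methyl 3,3-dibromoprop-2-enoate | COC(=O)C=C(Br)Br
F5 | step 7 | methyl 3-bromo-3-(2-{[(tert-butyldimethylsilyl)oxy]methyl}-4-methoxy-6-[(3-methylbut-2-en-1-yl)oxy]phenoxy)prop-2-enoate (mixture of geometrical isomers) | COC(=O)C=C(Br)Oc1c(CO[Si](C)(C)C(C)(C)C)cc(OC)cc1OCC=C(C)C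
F6 | step 2 | 2-hydroxy-5-methoxybenzaldehyde | COc1ccc(O)c(C=O)c1
F7 | step 2 | 3-bromo-2-hydroxy-5-methoxybenzaldehyde | COc1cc(Br)c(O)c(C=O)c1
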